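**Retrosynthetic overview**

- Numbering: ring A is C10–C1–C2–C3–C4–C5 (C3 acetate, C4 and C5 methyls) and ring B is C5–C6–C7–C8–C9–C10 (C7 acetyl, C8 ketone, C9 angelate, C10 hydroxyl). β is the face of the C5 methyl, and bicyclic compounds are named as decalins with these locants.
- Late disconnections: the C7 acetyl comes from a Stille coupling on a 7-iodo-6-en-8-one; the C9 ester comes from opening a 9β,10β-epoxide at C9 with angelate (inversion); the epoxide and the 6,7-alkene come from the 9(10)-en-8-one 13.
- Ring B is closed by aldol condensation (C9–C10) of a methyl ketone unmasked from a vinyl chloride. The C3 acetate comes from a face-selective reduction of the C3 ketone freed from a dimethyl ketal.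
- The strategy rests on the vicinal pair C4 (H, CH3) and quaternary C5 (CH3, C6) of ring A with cis methyls. C4–CH3 and C5–C6 are made in one flask by copper-catalysed enantioselective methyl transfer from AlMe3 to 4,4-dimethoxy-2-methylcyclohex-2-enone, then anti alkylation of the enolate with (E)-1,3-dichlorobut-2-ene.
- Ring order: ring A is present from the start (dearomatized 4-methoxy-2-methylphenol); ring B is closed second (step 8).

Key step: step 3

Remark: the ligand antipode named in step 3 is assumed to deliver methyl to the face of 3 that gives the (3R) centre; the sense is to be confirmed on the first run, and the mirror-image ligand is used if it is opposite.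
Remark: the alkene geometry of 5 is erased in step 7, so the (E) isomer is written but a geometric mixture would serve equally.

**Route**

Step 1
Reactants: 1 4-methoxy-2-methylphenol
Product: 2 4,4-dimethoxy-2-methylcyclohexa-2,5-dien-1-one
Conditions: PhI(OAc)2, MeOH, 0 °C
Reagents that add atoms: methanol, CO
Why: Oxidative dearomatization of a para-methoxyphenol by the hypervalent iodine reagent, with methanol trapping the phenoxonium ion at C4, is the standard quinone monoketal synthesis.

Step 2
Reactants: 2 4,4-dimethoxy-2-methylcyclohexa-2,5-dien-1-one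
Product: 3 4,4-dimethoxy-2-methylcyclohex-2-en-1-one
Conditions: H2 (1 atm), RhCl(PPh3)3 (5 mol %), benzene, rt
Reagents that add atoms: none
Why: Homogeneous hydrogenation with the rhodium–phosphine complex should reduce the cis-disubstituted C5=C6 bond much faster than the methyl-bearing trisubstituted C2=C3 bond, as in the selective 1,2-reduction of cross-conjugated 1,4-dien-3-ones.

Step 3
Reactants: 3 4,4-dimethoxy-2-methylcyclohex-2-en-1-one; 4 trimethylaluminium; 5 (E)-1,3-dichlorobut-2-ene
Product: 8 (2R,3R)-2-[(E)-3-chlorobut-2-enyl]-4,4-dimethoxy-2,3-dimethylcyclohexan-1-one, via dimethylaluminium enolate 6 (not isolated), via lithium aluminate enolate 7 (not isolated)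
Conditions: copper thiophene-2-carboxylate (CuTC, monovalent copper, 5 mol %), O,O′-(biphenyl-2,2′-diyl) N,N-bis[(R)-1-phenylethyl]phosphoramidite (10 mol %), Et2O, −30 °C; then MeLi (1.0 equiv), THF/DMPU, −30 °C; then 5, Bu4NI (10 mol %), −30 → 0 °C
Reagents that add atoms: none
Why: A chiral copper–methyl species formed from CuTC, the phosphoramidite and 4 binds the enone of 3 as a π-complex, adds at C3 to give a trivalent copper intermediate and forms the C3–CH3 bond by reductive elimination, leaving the regiodefined enolate 6; MeLi converts it into the more nucleophilic aluminate 7, which displaces the primary allylic chloride of 5 in an SN2 alkylation at C2. The closest known reaction type is the copper/phosphoramidite-catalysed conjugate addition of trialkylaluminium reagents to 2-substituted cyclohexenones with trapping of the aluminium enolate by a reactive halide in the same flask. No ring is closed. The C3 centre (C4 of the target) is set by the ligand, which selects the enone face for methyl delivery; the quaternary C2 centre (C5 of the target) is set by the new C3 methyl, which sits pseudoaxially in the enolate and sends the electrophile to the opposite face, so the two methyls end up cis. The step needs 1,4- over 1,2-addition (secured by copper catalysis in ether at low temperature), C-alkylation at the methyl-bearing enolate carbon only (secured because the enolate is formed regiospecifically and is not equilibrated), and reaction at the CH2Cl end of 5 (the vinylic chloride is inert to SN2). The gem-dimethoxy group next to C3 is the main steric burden.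

Step 4
Reactants: 8 (2R,3R)-2-[(E)-3-chlorobut-2-enyl]-4,4-dimethoxy-2,3-dimethylcyclohexan-1-one
Product: 9 (2R,3R)-2-[(E)-3-chlorobut-2-enyl]-2,3-dimethylcyclohexane-1,4-dione
Conditions: oxalic acid (10 mol %), THF/H2O, rt
Reagents that add atoms: water, O
Why: Acid-catalysed ketal hydrolysis under conditions mild enough to leave the vinyl chloride intact and the C3 centre, now alpha to a ketone, unepimerized.

Step 5
Reactants: 9 (2R,3R)-2-[(E)-3-chlorobut-2-enyl]-2,3-dimethylcyclohexane-1,4-dione
Product: 10 (2R,3R,4S)-2-[(E)-3-chlorobut-2-enyl]-4-hydroxy-2,3-dimethylcyclohexan-1-one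
Conditions: LiBH(s-Bu)3 (1.05 equiv), THF, −78 °C; then H2O
Reagents that add atoms: none
Why: Sterically controlled reduction with a bulky trialkylborohydride should reach the C4 carbonyl along its equatorial trajectory (the axial one is blocked by the axial C2 methyl), giving the axial alcohol cis to the C3 methyl, while the C1 carbonyl next to the quaternary C2 is shielded on both faces.

Step 6
Reactants: 10 (2R,3R,4S)-2-[(E)-3-chlorobut-2-enyl]-4-hydroxy-2,3-dimethylcyclohexan-1-one
Product: 11 (1S,2R,3R)-3-[(E)-3-chlorobut-2-enyl]-2,3-dimethyl-4-oxocyclohexyl acetate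
Conditions: Ac2O, pyridine, DMAP (cat.), CH2Cl2, rt
Reagents that add atoms: acetic anhydride, CC(=O)OC(C)=O
Why: DMAP-catalysed acylation installs the C3 acetate of the target at a stage where it also removes the free hydroxyl before the acidic steps.

Step 7
Reactants: 11 (1S,2R,3R)-3-[(E)-3-chlorobut-2-enyl]-2,3-dimethyl-4-oxocyclohexyl acetate
Product: 12 (1S,2R,3R)-2,3-dimethyl-4-oxo-3-(3-oxobutyl)cyclohexyl acetate
Conditions: Hg(OAc)2 (1.1 equiv), 88% HCO2H, rt
Reagents that add atoms: water, O
Why: Wichterle-type unmasking, in which divalent mercury activates the chloroalkene for Markovnikov addition of water at the chlorine-bearing carbon, chloride is lost and the α-mercurio ketone is protonolysed to the methyl ketone; the acetate and the ring ketone should tolerate the medium.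

Step 8
Reactants: 12 (1S,2R,3R)-2,3-dimethyl-4-oxo-3-(3-oxobutyl)cyclohexyl acetate
Product: 13 (1R,2S,8aR)-1,8a-dimethyl-6-oxo-1,2,3,4,6,7,8,8a-octahydronaphthalen-2-yl acetate (3β-acetoxy-4β,5β-dimethyldecal-9(10)-en-8-one)
Conditions: p-TsOH·H2O (20 mol %), toluene, reflux, Dean–Stark
Reagents that add atoms: none
Why: Acid-catalysed intramolecular aldol condensation (the ring-closing half of a Robinson annulation) joins the methyl carbon of the side-chain ketone to the C10 carbonyl, and dehydration of the ketol drives the equilibrium to the conjugated octalenone; C4 is no longer alpha to a carbonyl and cannot epimerize.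

Step 9
Reactants: 13 3β-acetoxy-4β,5β-dimethyldecal-9(10)-en-8-one
Product: 14 3β-acetoxy-9β,10β-epoxy-4β,5β-dimethyldecalin-8-one
Conditions: t-BuOOH (in decane), benzyltrimethylammonium hydroxide (Triton B, 10 mol %), THF, 0 °C → rt
Reagents that add atoms: tert-butyl hydroperoxide, CC(C)(C)OO
Why: Weitz–Scheffer epoxidation, in which the peroxide anion should add axially to C10 on the face of the C5 methyl through the transition state leading to a cis-fused enolate (the course followed by 4-en-3-one steroids and 10-methyl octalenones), placing the C10 oxygen in its final β configuration; the near-anhydrous medium spares the acetate.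

Step 10
Reactants: 14 3β-acetoxy-9β,10β-epoxy-4β,5β-dimethyldecalin-8-one
Product: 16 3β-acetoxy-9β,10β-epoxy-4β,5β-dimethyldecal-6-en-8-one, via trimethylsilyl enol ether 15 (not isolated)
Conditions: LiN(SiMe3)2, Me3SiCl, THF, −78 °C; then Pd(OAc)2 (1.1 equiv), MeCN, rt
Reagents that add atoms: none
Why: Saegusa–Ito dehydrogenation, for which the epoxy ketone can enolize only toward C7, so the silyl enol ether is palladated at C7 by divalent palladium and β-hydride elimination of H6 gives the 6-en-8-one.

Step 11
Reactants: 16 3β-acetoxy-9β,10β-epoxy-4β,5β-dimethyldecal-6-en-8-one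
Product: 17 3β-acetoxy-9α-[(Z)-2-methylbut-2-enoyloxy]-10β-hydroxy-4β,5β-dimethyldecal-6-en-8-one
Conditions: angelic acid (4 equiv), cesium (Z)-2-methylbut-2-enoate (0.5 equiv, preformed), DMF, 45 °C
Reagents that add atoms: (Z)-2-methylbut-2-enoic acid (angelic acid), C/C=C(/C)C(=O)O
Why: Proposed new method: the carboxylate should attack C9 in an SN2 reaction anti to the epoxide C–O bond (C9 is secondary and activated by the adjacent C8 carbonyl, whereas C10 is tertiary and neopentyl-like), inverting C9 to the 9α ester while the 10β oxygen is retained and protonated by the buffering acid, and because the ester forms by carboxylate alkylation the acyl group is never activated and the Z geometry is not at risk; the closest known reaction types are the opening of α,β-epoxy ketones at the α-carbon by thiolates, halides and azide and the SN2 displacement of α-halo ketones by cesium carboxylates.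

Step 12
Reactants: 17 3β-acetoxy-9α-[(Z)-2-methylbut-2-enoyloxy]-10β-hydroxy-4β,5β-dimethyldecal-6-en-8-one
Product: 18 3β-acetoxy-9α-[(Z)-2-methylbut-2-enoyloxy]-10β-hydroxy-7-iodo-4β,5β-dimethyldecal-6-en-8-one
Conditions: I2 (2 equiv), pyridine/CH2Cl2, rt, dark
Reagents that add atoms: iodine, II
Why: α-Iodination of an enone by addition–elimination (pyridine adds to C6, the enolate is iodinated at C7, pyridine is expelled), known for 4,4-disubstituted cyclohexenones; light is excluded to spare the angelate geometry.

Step 13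
Reactants: 18 3β-acetoxy-9α-[(Z)-2-methylbut-2-enoyloxy]-10β-hydroxy-7-iodo-4β,5β-dimethyldecal-6-en-8-one
Product: 20 (1S,4aR,5R,6S,8aR)-6-acetoxy-3-acetyl-8a-hydroxy-4a,5-dimethyl-2-oxo-1,2,4a,5,6,7,8,8a-octahydronaphthalen-1-yl (2Z)-2-methylbut-2-enoate, via ethoxyvinyl dienone 19 (not isolated)
Conditions: tributyl(1-ethoxyvinyl)stannane, Pd2(dba)3 (2.5 mol %), AsPh3 (10 mol %), CuI (10 mol %), DMF, 40 °C; then 1 M HCl, THF, 0 °C
Reagents that add atoms: tributyl(1-ethoxyvinyl)stannane, CCCC[Sn](CCCC)(CCCC)C(=C)OCC; water, O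
Why: Stille coupling of the α-iodo enone with an acetyl anion equivalent, followed by hydrolysis of the enol ether on acidic work-up, reveals the sensitive 2-acetyl enone only in the last operation.

**Compound list**

1 | 4-methoxy-2-methylphenol | COc1ccc(O)c(C)c1 | starting material
2 | 4,4-dimethoxy-2-methylcyclohexa-2,5-dien-1-one | COC1(OC)C=CC(=O)C(C)=C1 | intermediate
3 | 4,4-dimethoxy-2-methylcyclohex-2-en-1-one | COC1(OC)CCC(=O)C(C)=C1 | intermediate
4 | trimethylaluminium | C[Al](C)C | starting material
5 | (E)-1,3-dichlorobut-2-ene | ClC/C=C(\C)Cl | starting material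
6 | dimethylaluminium (3R)-4,4-dimethoxy-2,3-dimethylcyclohex-1-en-1-olate (not isolated) | C[Al](C)OC1=C(C)[C@@H](C)C(OC)(OC)CC1 | intermediate
7 | lithium trimethyl[(3R)-4,4-dimethoxy-2,3-dimethylcyclohex-1-en-1-olato]aluminate (not isolated) | [Li+].C[Al-](C)(C)OC1=C(C)[C@@H](C)C(OC)(OC)CC1 | intermediate
8 | (2R,3R)-2-[(E)-3-chlorobut-2-enyl]-4,4-dimethoxy-2,3-dimethylcyclohexan-1-one | Cl/C(C)=C/C[C@]1(C)[C@@H](C)C(OC)(OC)CCC1=O | intermediate
9 | (2R,3R)-2-[(E)-3-chlorobut-2-enyl]-2,3-dimethylcyclohexane-1,4-dione | Cl/C(C)=C/C[C@]1(C)[C@@H](C)C(=O)CCC1=O | intermediate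
10 | (2R,3R,4S)-2-[(E)-3-chlorobut-2-enyl]-4-hydroxy-2,3-dimethylcyclohexan-1-one | Cl/C(C)=C/C[C@]1(C)[C@@H](C)[C@@H](O)CCC1=O | intermediate
11 | (1S,2R,3R)-3-[(E)-3-chlorobut-2-enyl]-2,3-dimethyl-4-oxocyclohexyl acetate | Cl/C(C)=C/C[C@]1(C)[C@@H](C)[C@@H](OC(C)=O)CCC1=O | intermediate
12 | (1S,2R,3R)-2,3-dimethyl-4-oxo-3-(3-oxobutyl)cyclohexyl acetate | CC(=O)CC[C@]1(C)[C@@H](C)[C@@H](OC(C)=O)CCC1=O | intermediate
13 | (1R,2S,8aR)-1,8a-dimethyl-6-oxo-1,2,3,4,6,7,8,8a-octahydronaphthalen-2-yl acetate | O=C1CC[C@]2(C)[C@@H](C)[C@@H](OC(C)=O)CCC2=C1 | intermediate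
14 | 3β-acetoxy-9β,10β-epoxy-4β,5β-dimethyldecalin-8-one | CC(=O)O[C@H]1CC[C@]23O[C@H]2C(=O)CC[C@]3(C)[C@H]1C | intermediate
15 | 3β-acetoxy-9β,10β-epoxy-4β,5β-dimethyl-8-(trimethylsilyloxy)decal-7-ene (not isolated) | CC(=O)O[C@H]1CC[C@]23O[C@H]2C(O[Si](C)(C)C)=CC[C@]3(C)[C@H]1C | intermediate
16 | 3β-acetoxy-9β,10β-epoxy-4β,5β-dimethyldecal-6-en-8-one | CC(=O)O[C@H]1CC[C@]23O[C@H]2C(=O)C=C[C@]3(C)[C@H]1C | intermediate
17 | 3β-acetoxy-9α-[(Z)-2-methylbut-2-enoyloxy]-10β-hydroxy-4β,5β-dimethyldecal-6-en-8-one | C/C=C(/C)C(=O)O[C@@H]1C(=O)C=C[C@]2(C)[C@@H](C)[C@@H](OC(C)=O)CC[C@]12O | intermediate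
18 | 3β-acetoxy-9α-[(Z)-2-methylbut-2-enoyloxy]-10β-hydroxy-7-iodo-4β,5β-dimethyldecal-6-en-8-one | C/C=C(/C)C(=O)O[C@@H]1C(=O)C(I)=C[C@]2(C)[C@@H](C)[C@@H](OC(C)=O)CC[C@]12O | intermediate
19 | 3β-acetoxy-9α-[(Z)-2-methylbut-2-enoyloxy]-7-(1-ethoxyvinyl)-10β-hydroxy-4β,5β-dimethyldecal-6-en-8-one (not isolated) | C/C=C(/C)C(=O)O[C@@H]1C(=O)C(C(=C)OCC)=C[C@]2(C)[C@@H](C)[C@@H](OC(C)=O)CC[C@]12O | intermediate
20 | (1S,4aR,5R,6S,8aR)-6-acetoxy-3-acetyl-8a-hydroxy-4a,5-dimethyl-2-oxo-1,2,4a,5,6,7,8,8a-octahydronaphthalen-1-yl (2Z)-2-methylbut-2-enoate | C/C=C(/C)C(=O)O[C@@H]1C(=O)C(C(C)=O)=C[C@]2(C)[C@@H](C)[C@@H](OC(C)=O)CC[C@]12O | target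

**Step count and risk**

Total steps: 13. Longest linear sequence: 13 steps (from 1; the route is fully linear).

Steps most likely to fail:

1. Step 11 (proposed new method). Attack of the carboxylate at the hindered C9 may be slow, and the product may lose water across C9–C10 by base-induced elimination or epimerize at C9. The fallback uses known reactions, sets out from 16 and returns at 17. The C9–O bond of 16 is cleaved reductively with Na[PhSeB(OEt)3] ((PhSe)2, NaBH4, EtOH, AcOH, 0 °C) to the ketol 3β-acetoxy-10β-hydroxy-4β,5β-dimethyldecal-6-en-8-one F1. Its dianion (LiN(SiMe3)2, 2.2 equiv, THF, −78 °C; C9 is the only enolizable position) is hydroxylated with 2-(phenylsulfonyl)-3-phenyloxaziridine, expected on the convex β face, to the cis-diol 3β-acetoxy-9β,10β-dihydroxy-4β,5β-dimethyldecal-6-en-8-one F2. Mitsunobu esterification with angelic acid (PPh3, DIAD, toluene, 0 °C → rt) then inverts C9 and gives 17.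

2. Step 3 (key step). Conjugate addition may stall at the carbon flanked by the ketal, and alkylation of the aluminium enolate in the same flask may be slow enough to erode the anti selectivity or leave unalkylated ketone. The fallback sets out from 3 and returns at 8. The copper-catalysed addition of 4 is run alone, with excess reagent and longer time if needed, and the aluminium enolate is silylated (Me3SiOTf, Et3N, THF) to the isolable [(3R)-4,4-dimethoxy-2,3-dimethylcyclohex-1-en-1-yl]oxytrimethylsilane F3, on which enantiomeric purity can be checked. The lithium enolate is then released with MeLi (THF, 0 °C) and alkylated with 5 in THF/DMPU to give 8.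

3. Step 9. The nucleophilic epoxidation may show poor facial selectivity (attack on the face away from the C5 methyl) or be slow at the fully substituted C10, which would put the C10 oxygen on the wrong face. The fallback sets out from 13 and returns at 14. Luche reduction (NaBH4, CeCl3·7H2O, MeOH, −40 °C) should give the pseudo-equatorial allylic alcohol 3β-acetoxy-4β,5β-dimethyldecal-9(10)-en-8β-ol F4. Hydroxyl-directed epoxidation (VO(acac)2, t-BuOOH, CH2Cl2, 0 °C) places the epoxide syn to the 8β-hydroxyl and gives 3β-acetoxy-9β,10β-epoxy-4β,5β-dimethyldecalin-8β-ol F5. Dess–Martin oxidation (NaHCO3, CH2Cl2) returns to 14.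

Further compounds

F1 | step 11 | 3β-acetoxy-10β-hydroxy-4β,5β-dimethyldecal-6-en-8-one | C1C(=O)C=C[C@]2(C)[C@@H](C)[C@@H](OC(C)=O)CC[C@]12O
F2 | step 11 | 3β-acetoxy-9β,10β-dihydroxy-4β,5β-dimethyldecal-6-en-8-one | O[C@H]1C(=O)C=C[C@]2(C)[C@@H](C)[C@@H](OC(C)=O)CC[C@]12O
F3 | step 3 | [(3R)-4,4-dimethoxy-2,3-dimethylcyclohex-1-en-1-yl]oxytrimethylsilane | C[Si](C)(C)OC1=C(C)[C@@H](C)C(OC)(OC)CC1
F4 | step 9 | 3β-acetoxy-4β,5β-dimethyldecal-9(10)-en-8β-ol | O[C@H]1CC[C@]2(C)[C@@H](C)[C@@H](OC(C)=O)CCC2=C1
F5 | step 9 | 3β-acetoxy-9β,10β-epoxy-4β,5β-dimethyldecalin-8β-ol | CC(=O)O[C@H]1CC[C@]23O[C@H]2[C@@H](O)CC[C@]3(C)[C@H]1C
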